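**Strategy**

The cyclohexane ring (C1 tertiary carbinol, C2 quaternary carbon, C3 bearing the hydroxypropyl arm, C4 alkylidene carbon, C5, C6) is divided into the halves C3–C4–C5 and C6–C1–C2. The bonds C2–C3 and C5–C6 each join carbons α to the 1,4-related functionalised carbons C1 and C4, unions of like polarity. A one-flask [3+3] annulation solves this: lithiated 6-methyl-3,4-dihydro-2H-pyran (masked C4 ketone plus hydroxypropyl arm) is alkylated by a tetrasubstituted 2,3-epoxy triflate from a Sharpless epoxidation (C5–C6), then BF3 triggers enol-ether attack on the quaternary oxirane carbon (C2–C3). Later retro-oxa-Michael opening of the pyran unveils enal and alcohol; a Suzuki coupling adds the epoxy-terpenoid chain.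

Key step: step 6

Remark: the side-chain oxirane is read from the SMILES as cis-configured (2R,3S) and is therefore taken from nerol; 6-methyl-3,4-dihydro-2H-pyran and the trimethylsilyl enol ether of propanal are taken as commercial.

**Route**

Step 1
Reactants: 1 pent-3-yn-1-ol
Product: 2 5-iodopent-2-yne
Conditions: I2, PPh3, imidazole, CH2Cl2, 0 → 23 °C
Reagents that add atoms: iodine (II)
Why: Appel-type iodination converts the primary alcohol into the iodide by SN2 displacement of the oxyphosphonium intermediate and leaves the internal alkyne untouched.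

Step 2
Reactants: 3 prop-2-yn-1-ol; 2 5-iodopent-2-yne
Product: 5 octa-2,6-diyn-1-ol, via dilithio alkoxide 4 (not isolated)
Conditions: n-BuLi (2 equiv), THF/DMPU, −78 → 0 °C; then 2, 0 → 23 °C; H2O
Reagents that add atoms: none
Why: The carbon terminus of the O,C-dilithio species 4 is its more nucleophilic site and undergoes acetylide SN2 alkylation with the primary iodide.

Step 3
Reactants: 5 octa-2,6-diyn-1-ol
Product: 7 (2E)-2,3-dimethyloct-2-en-6-yn-1-ol, via alkenylmagnesium chelate 6 (not isolated)
Conditions: MeMgBr (excess), CuI (cat.), THF, reflux; then MeI, 0 → 23 °C; H2O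
Reagents that add atoms: methylmagnesium bromide (C[Mg]Br); iodomethane (CI)
Why: Copper-catalysed anti-carbomagnesiation of the propargylic alkoxide delivers methyl to C2 and magnesium to C3 within a five-membered chelate (the remote alkyne has no directing group and should not react), and copper-mediated methylation of the alkenyl–magnesium bond of 6 with retention should give the E-tetrasubstituted alkene.

Step 4
Reactants: 7 (2E)-2,3-dimethyloct-2-en-6-yn-1-ol
Product: 8 [(2S,3S)-2,3-dimethyl-3-(pent-3-yn-1-yl)oxiran-2-yl]methanol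
Conditions: Ti(OiPr)4 (cat.), L-(+)-diethyl tartrate (cat.), t-BuOOH, 4 Å molecular sieves, CH2Cl2, −20 °C
Reagents that add atoms: tert-butyl hydroperoxide (CC(C)(C)OO)
Why: Katsuki–Sharpless asymmetric epoxidation of the tetrasubstituted allylic alcohol with the L-(+)-tartrate should deliver oxygen to the face that gives the (2S,3S)-oxirane, which fixes the absolute configuration of the future ring carbons C1 and C2.

Step 5
Reactants: 8 [(2S,3S)-2,3-dimethyl-3-(pent-3-yn-1-yl)oxiran-2-yl]methanol
Product: 9 [(2S,3S)-2,3-dimethyl-3-(pent-3-yn-1-yl)oxiran-2-yl]methyl trifluoromethanesulfonate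
Conditions: Tf2O, 2,6-lutidine, CH2Cl2, −78 °C; used at once
Reagents that add atoms: trifluoromethanesulfonic anhydride (O=S(=O)(OS(=O)(=O)C(F)(F)F)C(F)(F)F)
Why: O-Sulfonylation of the primary alcohol at low temperature gives the glycidyl-type triflate without opening the hindered oxirane.

Step 6
Reactants: 10 6-methyl-3,4-dihydro-2H-pyran; 9 [(2S,3S)-2,3-dimethyl-3-(pent-3-yn-1-yl)oxiran-2-yl]methyl trifluoromethanesulfonate
Product: 13 tricyclic ketal (1R,6S,7S,8S)-7,8-dimethyl-7-(pent-3-yn-1-yl)-2,11-dioxatricyclo[6.2.1.0^1,6]undecane, via lithiated dihydropyran 11 (not isolated), via epoxy enol ether 12 (not isolated)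
Conditions: sec-BuLi (1 equiv), TMEDA, THF, −78 → −30 °C; then 9, −78 °C; then BF3·OEt2 (excess), −78 → −40 °C; NaHCO3 (aq)
Reagents that add atoms: none
Why: Proposed new method: lateral deprotonation of the allylic methyl group of 10 gives the 2-oxyallyllithium 11, whose exocyclic carbon displaces the primary triflate of 9 (SN2) to form the C5–C6 bond and enol ether 12; BF3 then activates the oxirane, the enol-ether β-carbon (C3) attacks the fully substituted oxirane carbon (C2) anti to the breaking C–O bond, and the resulting tetrahydropyranyl oxocarbenium ion is captured by the liberated C1 alkoxide to give ketal 13. The closest known reaction types are the α,α′-annulation of ketone enamines with 1,3-bis-electrophiles and the epoxide-initiated cation–olefin cyclisation with enol-ether or enol-silane terminators. The carbocycle closes by 6-endo opening of the oxirane through a chair transition state, and the bridging ketal ring closes 5-exo-trig onto the oxocarbenium carbon. C1 keeps and C2 inverts the configuration installed by the epoxidation, while C3 is set by the ring-locked Z geometry of the enol ether, which places its ring CH2 equatorial and cis to the C2 methyl group in the chair. The step needs alkylation at CH2OTf and not at the oxirane, reaction of 11 at its exocyclic terminus, and 6-endo and not 5-exo opening; these should be secured by the far higher reactivity of the triflate over the shielded tetrasubstituted oxirane, by the less hindered primary terminus of the oxyallyl anion, and by the preference of π-nucleophiles for six-membered chair closure when both oxirane carbons are equally substituted.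

Step 7
Reactants: 13 tricyclic ketal
Product: 15 (1R,6S,7S,8S)-7-[(3E)-4-iodopent-3-en-1-yl]-7,8-dimethyl-2,11-dioxatricyclo[6.2.1.0^1,6]undecane, via alkenylzirconocene 14 (not isolated)
Conditions: Cp2Zr(H)Cl (excess), THF, 23 → 45 °C; then I2, 0 °C
Reagents that add atoms: iodine (II)
Why: Syn-hydrozirconation of the internal alkyne with equilibration by excess hydride should place zirconium on the less hindered methyl-bearing carbon, and iodinolysis of 14 with retention gives the E-iodoalkene while the ketal is inert.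

Step 8
Reactants: 15 iodoalkenyl tricyclic ketal; 16 (Z)-trimethyl(prop-1-en-1-yloxy)silane
Product: 18 (2Z)-2-[(2R,3S,4S)-4-hydroxy-2-(3-hydroxypropyl)-3-[(3E)-4-iodopent-3-en-1-yl]-3,4-dimethylcyclohexylidene]propanal, via β-alkoxy aldehyde 17 (not isolated)
Conditions: TMSOTf (cat.), CH2Cl2, −78 °C; then DBU, 0 → 23 °C; then K2CO3 (cat.), MeOH, 23 °C
Reagents that add atoms: none
Why: Mukaiyama aldol-type addition of the aldehyde enol silane to the oxocarbenium ion released by opening of the strained bridging C–O bond of the ketal (with silyl transfer to the C1 oxygen) gives 17, whose E1cB (retro-oxa-Michael) loss of the ring alkoxide unveils the primary alcohol and the tetrasubstituted enal while methanolysis frees the tertiary alcohol, and the reversible elimination should settle on the Z-enal in which the small formyl group and not the methyl group lies beside the substituted ring carbon C3.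

Step 9
Reactants: 19 nerol, (2Z)-3,7-dimethylocta-2,6-dien-1-ol
Product: 20 [(2R,3S)-3-methyl-3-(4-methylpent-3-en-1-yl)oxiran-2-yl]methanol
Conditions: Ti(OiPr)4 (cat.), D-(−)-diethyl tartrate (cat.), t-BuOOH, 4 Å molecular sieves, CH2Cl2, −20 °C
Reagents that add atoms: tert-butyl hydroperoxide (CC(C)(C)OO)
Why: Katsuki–Sharpless asymmetric epoxidation with the D-(−)-tartrate epoxidises only the allylic-alcohol double bond of the Z-alkene, from the face that should give the cis-(2R,3S)-oxirane.

Step 10
Reactants: 20 [(2R,3S)-3-methyl-3-(4-methylpent-3-en-1-yl)oxiran-2-yl]methanol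
Product: 21 (2S,3S)-3-methyl-3-(4-methylpent-3-en-1-yl)oxirane-2-carbaldehyde
Conditions: TEMPO (cat.), PhI(OAc)2, CH2Cl2, 23 °C
Reagents that add atoms: none
Why: TEMPO-catalysed oxidation through the oxoammonium ion converts the primary alcohol into the aldehyde under near-neutral conditions that preserve the oxirane and its stereocentres.

Step 11
Reactants: 21 (2S,3S)-3-methyl-3-(4-methylpent-3-en-1-yl)oxirane-2-carbaldehyde
Product: 22 (2S,3R)-3-ethenyl-2-methyl-2-(4-methylpent-3-en-1-yl)oxirane
Conditions: Ph3PCH3Br, KN(SiMe3)2, THF, −78 → 0 °C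
Reagents that add atoms: methyltriphenylphosphonium bromide (C[P+](c1ccccc1)(c1ccccc1)c1ccccc1.[Br-])
Why: Wittig methylenation with the non-stabilised ylide converts the aldehyde into the vinyl oxirane, and the low temperature should prevent epimerisation at the α-carbon.

Step 12
Reactants: 22 (2S,3R)-3-ethenyl-2-methyl-2-(4-methylpent-3-en-1-yl)oxirane; 18 iodoalkenyl enal diol
Product: 24 target, (2Z)-2-[(2R,3S,4S)-4-hydroxy-2-(3-hydroxypropyl)-3,4-dimethyl-3-{(3E)-4-methyl-6-[(2R,3S)-3-methyl-3-(4-methylpent-3-en-1-yl)oxiran-2-yl]hex-3-en-1-yl}cyclohexylidene]propanal, via alkylborane 23 (not isolated)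
Conditions: 9-BBN (1 equiv), THF, 0 → 23 °C; then 18, PdCl2(dppf) (cat.), AsPh3, Cs2CO3, DMF/H2O, 23 °C
Reagents that add atoms: none
Why: Anti-Markovnikov hydroboration of the terminal vinyl group gives the B-alkyl-9-BBN 23, and its B-alkyl Suzuki–Miyaura coupling with the iodoalkene proceeds with retention of the E geometry under mild base that the enal, the free hydroxyl groups and the oxirane should tolerate.

**Compound list**

1 | pent-3-yn-1-ol | CC#CCCO | starting material
2 | 5-iodopent-2-yne | CC#CCCI | intermediate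
3 | prop-2-yn-1-ol | C#CCO | starting material
4 | dilithio alkoxide of prop-2-yn-1-ol (O,C-dianion) | [Li]C#CCO[Li] | intermediate
5 | octa-2,6-diyn-1-ol | CC#CCCC#CCO | intermediate
6 | bromomagnesium (2Z)-3-(bromomagnesio)-2-methyloct-2-en-6-yn-1-olate (chelate, Mg cis to CH2O) | CC#CCC/C([Mg]Br)=C(\C)CO[Mg]Br | intermediate
7 | (2E)-2,3-dimethyloct-2-en-6-yn-1-ol | OC/C(C)=C(C)/CCC#CC | intermediate
8 | [(2S,3S)-2,3-dimethyl-3-(pent-3-yn-1-yl)oxiran-2-yl]methanol | OC[C@]1(C)O[C@@]1(C)CCC#CC | intermediate
9 | [(2S,3S)-2,3-dimethyl-3-(pent-3-yn-1-yl)oxiran-2-yl]methyl trifluoromethanesulfonate | O=S(=O)(OC[C@]1(C)O[C@@]1(C)CCC#CC)C(F)(F)F | intermediate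
10 | 6-methyl-3,4-dihydro-2H-pyran | CC1=CCCCO1 | starting material
11 | (3,4-dihydro-2H-pyran-6-ylmethyl)lithium | [Li]CC1=CCCCO1 | intermediate
12 | 6-{2-[(2S,3S)-2,3-dimethyl-3-(pent-3-yn-1-yl)oxiran-2-yl]ethyl}-3,4-dihydro-2H-pyran | O1CCCC=C1CC[C@]1(C)O[C@@]1(C)CCC#CC | intermediate
13 | (1R,6S,7S,8S)-7,8-dimethyl-7-(pent-3-yn-1-yl)-2,11-dioxatricyclo[6.2.1.0^1,6]undecane (7-oxabicyclo[2.2.1]heptane ketal fused to a tetrahydropyran) | C[C@@]12CC[C@]3(O1)OCCC[C@H]3[C@]2(C)CCC#CC | intermediate
14 | chlorobis(cyclopentadienyl)zirconium (2E)-alk-2-en-2-yl derivative of 13 (Zr trans to the chain) | C[C@@]12CC[C@]3(O1)OCCC[C@H]3[C@]2(C)CC/C=C(\C)[Zr](Cl)(C1C=CC=C1)C1C=CC=C1 | intermediate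
15 | (1R,6S,7S,8S)-7-[(3E)-4-iodopent-3-en-1-yl]-7,8-dimethyl-2,11-dioxatricyclo[6.2.1.0^1,6]undecane | C[C@@]12CC[C@]3(O1)OCCC[C@H]3[C@]2(C)CC/C=C(\C)I | intermediate
16 | (Z)-trimethyl(prop-1-en-1-yloxy)silane | C/C=C\O[Si](C)(C)C | starting material
17 | 2-[(4aS,5S,6S)-5-[(3E)-4-iodopent-3-en-1-yl]-5,6-dimethyl-6-[(trimethylsilyl)oxy]octahydro-2H-chromen-8a-yl]propanal (epimers at C8a and at the aldehyde α-carbon) | C[C@]1(O[Si](C)(C)C)CCC2(C(C)C=O)OCCC[C@H]2[C@]1(C)CC/C=C(\C)I | intermediate
18 | (2Z)-2-[(2R,3S,4S)-4-hydroxy-2-(3-hydroxypropyl)-3-[(3E)-4-iodopent-3-en-1-yl]-3,4-dimethylcyclohexylidene]propanal | I/C(C)=C/CC[C@@]1(C)[C@H](CCCO)/C(=C(/C)C=O)CC[C@]1(C)O | intermediate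
19 | nerol, (2Z)-3,7-dimethylocta-2,6-dien-1-ol | CC(C)=CCC/C(C)=C\CO | starting material
20 | [(2R,3S)-3-methyl-3-(4-methylpent-3-en-1-yl)oxiran-2-yl]methanol | CC(C)=CCC[C@]1(C)O[C@@H]1CO | intermediate
21 | (2S,3S)-3-methyl-3-(4-methylpent-3-en-1-yl)oxirane-2-carbaldehyde | CC(C)=CCC[C@]1(C)O[C@@H]1C=O | intermediate
22 | (2S,3R)-3-ethenyl-2-methyl-2-(4-methylpent-3-en-1-yl)oxirane | CC(C)=CCC[C@]1(C)O[C@@H]1C=C | intermediate
23 | 9-{2-[(2R,3S)-3-methyl-3-(4-methylpent-3-en-1-yl)oxiran-2-yl]ethyl}-9-borabicyclo[3.3.1]nonane | CC(C)=CCC[C@]1(C)O[C@@H]1CCB1C2CCCC1CCC2 | intermediate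
24 | (2Z)-2-[(2R,3S,4S)-4-hydroxy-2-(3-hydroxypropyl)-3,4-dimethyl-3-{(3E)-4-methyl-6-[(2R,3S)-3-methyl-3-(4-methylpent-3-en-1-yl)oxiran-2-yl]hex-3-en-1-yl}cyclohexylidene]propanal | CC(C)=CCC[C@]1(C)O[C@@H]1CC/C(C)=C/CC[C@@]1(C)[C@H](CCCO)/C(=C(/C)C=O)CC[C@]1(C)O | target

**Step count and risks**

Total step count: 12. Longest linear sequence: 9 steps (steps 1–8 and 12).

Steps most likely to fail:

1. Step 6 (proposed new method). The lateral lithiation may be incomplete, or the oxyallyl anion may be alkylated at its ring carbon. In the Lewis-acid stage the oxirane may open in the 5-exo sense or rearrange before the enol ether attacks. Fallback by known, stepwise chemistry, setting out from 10 and 9 and returning at 13: aqueous HCl hydrolyses 10 to 6-hydroxyhexan-2-one F1, which TBSCl and imidazole convert into 6-[(tert-butyldimethylsilyl)oxy]hexan-2-one F2. Its kinetic methyl-side enolate (LiN(iPr)2, THF, −78 °C) is alkylated with 9 to give 7-[(tert-butyldimethylsilyl)oxy]-1-[(2S,3S)-2,3-dimethyl-3-(pent-3-yn-1-yl)oxiran-2-yl]heptan-3-one F3. Bu4NF then gives 7-hydroxy-1-[(2S,3S)-2,3-dimethyl-3-(pent-3-yn-1-yl)oxiran-2-yl]heptan-3-one F4. Treatment of F4 with BF3·OEt2 should effect cyclodehydration to 12 and its cyclisation, rejoining the route at 13.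

2. Step 8. The enol silane may fail to add to the hindered tertiary oxocarbenium ion, or the elimination may deliver the E-enal or epimerise C3 through dienolate formation. Fallback setting out from 15 and returning at 18: aqueous HCl in THF hydrolyses the ketal to (2S,3S,4S)-4-hydroxy-2-(3-hydroxypropyl)-3-[(3E)-4-iodopent-3-en-1-yl]-3,4-dimethylcyclohexan-1-one F5. Prop-1-en-2-ylmagnesium bromide with CeCl3 adds to the ketone to give (2S,3S,4S)-2-(3-hydroxypropyl)-3-[(3E)-4-iodopent-3-en-1-yl]-3,4-dimethyl-1-(prop-1-en-2-yl)cyclohexane-1,4-diol F6. Pyridinium chlorochromate oxidises the primary alcohol and effects the Babler–Dauben oxidative transposition of the tertiary allylic alcohol in the same operation, giving 3-[(1R,2S,3S,6Z)-3-hydroxy-2-[(3E)-4-iodopent-3-en-1-yl]-2,3-dimethyl-6-(1-oxopropan-2-ylidene)cyclohexyl]propanal F7. NaBH4 at −78 °C should reduce only the unconjugated aldehyde and return 18.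

3. Step 3. The chelated alkenylmagnesium 6 may be too unreactive toward iodomethane and be protonated on work-up to the trisubstituted alkene. Fallback setting out from 5 and returning at 7: the chelate 6 is formed as before and quenched with iodine to give (2Z)-3-iodo-2-methyloct-2-en-6-yn-1-ol F8. A Negishi coupling with MeZnCl and Pd(PPh3)4 (zerovalent palladium) installs the second methyl group with retention and rejoins the route at 7.

Further compounds
F1 | step 6 | 6-hydroxyhexan-2-one | CC(=O)CCCCO
F2 | step 6 | 6-[(tert-butyldimethylsilyl)oxy]hexan-2-one | CC(=O)CCCCO[Si](C)(C)C(C)(C)C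
F3 | step 6 | 7-[(tert-butyldimethylsilyl)oxy]-1-[(2S,3S)-2,3-dimethyl-3-(pent-3-yn-1-yl)oxiran-2-yl]heptan-3-one | CC(C)(C)[Si](C)(C)OCCCCC(=O)CC[C@]1(C)O[C@@]1(C)CCC#CC
F4 | step 6 | 7-hydroxy-1-[(2S,3S)-2,3-dimethyl-3-(pent-3-yn-1-yl)oxiran-2-yl]heptan-3-one | OCCCCC(=O)CC[C@]1(C)O[C@@]1(C)CCC#CC
F5 | step 8 | (2S,3S,4S)-4-hydroxy-2-(3-hydroxypropyl)-3-[(3E)-4-iodopent-3-en-1-yl]-3,4-dimethylcyclohexan-1-one | I/C(C)=C/CC[C@@]1(C)[C@H](CCCO)C(=O)CC[C@]1(C)O
F6 | step 8 | (2S,3S,4S)-2-(3-hydroxypropyl)-3-[(3E)-4-iodopent-3-en-1-yl]-3,4-dimethyl-1-(prop-1-en-2-yl)cyclohexane-1,4-diol | I/C(C)=C/CC[C@@]1(C)[C@H](CCCO)C(O)(C(C)=C)CC[C@]1(C)O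
F7 | step 8 | 3-[(1R,2S,3S,6Z)-3-hydroxy-2-[(3E)-4-iodopent-3-en-1-yl]-2,3-dimethyl-6-(1-oxopropan-2-ylidene)cyclohexyl]propanal | I/C(C)=C/CC[C@@]1(C)[C@H](CCC=O)/C(=C(/C)C=O)CC[C@]1(C)O
F8 | step 3 | (2Z)-3-iodo-2-methyloct-2-en-6-yn-1-ol | CC#CCC/C(I)=C(\C)CO
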